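**Plan**
- Retrosynthesis: the target is C2-symmetric about C8–C8'. Each of these adjacent stereocentres carries one CH2OH carbon (C9, C9') and one arylmethyl group (C7/C7' with identical 4-hydroxy-3,5-dimethoxyphenyl rings). Cutting C8–C9 and C8'–C9' leaves the symmetric (E)-1,4-diarylbut-2-ene, and cutting its C8=C8' bond gives two molecules of an allyl syringol.
- Forward: the phenol is masked as a pivalate, the chain is joined at C8=C8' by olefin self-metathesis, both one-carbon arms are added across that alkene as methyl esters in one operation, and a single hydride step reduces the esters and removes the pivalates. No ring is formed; the two arene rings are carried through.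
- Stereochemistry: syn addition of two identical carbons to the E alkene fixes the threo (C2) relation of C8/C8'. A chiral bis(oxazoline) ligand on palladium must select the Re,Re face, which corresponds to (8R,8'R).

Key step: step 3

Assumption: the sense of induction of the bis(oxazoline) ligand on a 1,2-dialkyl alkene is not established, so the ligand enantiomer that gives the (2R,3R) diester is chosen by a pilot run, both being equally accessible.

**Step 1**
Reactants: 1 4-allyl-2,6-dimethoxyphenol; 2 pivaloyl chloride
Product: 3 4-allyl-2,6-dimethoxyphenyl pivalate
Conditions: PivCl (1.2 equiv), Et3N (1.5 equiv), DMAP (5 mol%), CH2Cl2, 0 °C → rt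
Reagents that add atoms: pivaloyl chloride, CC(C)(C)C(=O)Cl
Why: DMAP-catalysed O-acylation of the hindered phenol should proceed cleanly, and the pivalate shields the oxidation-prone syringyl phenol from the ruthenium carbene and from the quinone-mediated carbonylation while remaining removable by hydride in the last step.

**Step 2**
Reactants: 3 4-allyl-2,6-dimethoxyphenyl pivalate (two molecules)
Product: 4 (E)-1,4-bis[3,5-dimethoxy-4-(pivaloyloxy)phenyl]but-2-ene
Conditions: second-generation Ru benzylidene catalyst [(H2IMes)(PCy3)Cl2Ru=CHPh] (2 mol%), 1,4-benzoquinone (10 mol%), CH2Cl2, 40 °C, N2 sweep; recrystallisation of the E isomer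
Reagents that add atoms: none
Why: olefin self-metathesis of a terminal allylarene is driven by loss of ethylene, secondary metathesis should equilibrate towards the more stable E alkene (purified further by crystallisation), and the quinone additive suppresses Ru–H-mediated migration of the double bond into conjugation.

**Step 3**
Reactants: 4 (E)-1,4-bis[3,5-dimethoxy-4-(pivaloyloxy)phenyl]but-2-ene; 5 carbon monoxide; 6 methanol
Product: 7 dimethyl (2R,3R)-2,3-bis[3,5-dimethoxy-4-(pivaloyloxy)benzyl]succinate
Conditions: Pd(OCOCF3)2 (5 mol%), 4,4'-diisopropyl-4,4',5,5'-tetrahydro-2,2'-bioxazole [iPr-BiOX] (6 mol%; the antipode that gives (2R,3R)-7), p-TsOH·H2O (5 mol%), 1,4-benzoquinone (1.5 equiv), CO (40 bar), MeOH/THF 1:4, 0 → 20 °C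
Reagents that add atoms: carbon monoxide, [C-]#[O+]; methanol, CO
Why: Proposed new method: methanol attacks CO on the cationic Pd(II)–bis(oxazoline) centre to give a Pd–CO2Me species, the E alkene inserts syn into this bond (first C–C bond), CO inserts into the new Pd–C bond with retention, and methanolysis of the acyl–Pd releases the second ester, after which benzoquinone returns Pd(0) to Pd(II). The closest known reaction type is the Pd(II)/α-diimine oxidative bis-alkoxycarbonylation of 1,2-disubstituted alkenes, which is syn-specific, together with chiral-ligand versions on styrenes and terminal alkenes; an enantioselective case on a 1,2-dialkyl alkene is not known. No ring is closed. Both stereocentres arise in one turnover: their threo (C2) relation follows from syn addition across the E double bond, and their absolute sense from the C2-symmetric ligand, which has to select the Re,Re face of the alkene to give (2R,3R). The step needs enantioface selectivity and suppression of β-hydride elimination and of allyl-to-propenyl isomerisation. The symmetric substrate removes any regiochemical question, the ester chelate of the alkyl–Pd intermediate and the high CO pressure should favour CO insertion over β-H loss, and excess benzoquinone scavenges Pd–H.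

**Step 4**
Reactants: 7 dimethyl (2R,3R)-2,3-bis[3,5-dimethoxy-4-(pivaloyloxy)benzyl]succinate
Product: 8 5,5'-dimethoxysecoisolariciresinol, (2R,3R)-2,3-bis(4-hydroxy-3,5-dimethoxybenzyl)butane-1,4-diol
Conditions: LiAlH4 (5 equiv), THF, 0 °C → rt, under N2; then H2O, aq. sodium potassium tartrate, EtOAc extraction
Reagents that add atoms: none
Why: lithium aluminium hydride reduction converts both methyl esters into the primary alcohols and cleaves both aryl pivalates by acyl reduction in the same operation, and because hydride addition is faster than enolisation the C8/C8' centres should pass unchanged into the (R,R) diol.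

**Compound list**
1 | 4-allyl-2,6-dimethoxyphenol | C=CCc1cc(OC)c(O)c(OC)c1 | starting material
2 | pivaloyl chloride (2,2-dimethylpropanoyl chloride) | CC(C)(C)C(=O)Cl | starting material
3 | 4-allyl-2,6-dimethoxyphenyl pivalate | C=CCc1cc(OC)c(OC(=O)C(C)(C)C)c(OC)c1 | intermediate
4 | (E)-1,4-bis[3,5-dimethoxy-4-(pivaloyloxy)phenyl]but-2-ene | COc1cc(C/C=C/Cc2cc(OC)c(OC(=O)C(C)(C)C)c(OC)c2)cc(OC)c1OC(=O)C(C)(C)C | intermediate
5 | carbon monoxide | [C-]#[O+] | starting material
6 | methanol | CO | starting material
7 | dimethyl (2R,3R)-2,3-bis[3,5-dimethoxy-4-(pivaloyloxy)benzyl]succinate | COC(=O)[C@H](Cc1cc(OC)c(OC(=O)C(C)(C)C)c(OC)c1)[C@@H](Cc1cc(OC)c(OC(=O)C(C)(C)C)c(OC)c1)C(=O)OC | intermediate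
8 | 5,5'-dimethoxysecoisolariciresinol, (2R,3R)-2,3-bis(4-hydroxy-3,5-dimethoxybenzyl)butane-1,4-diol | COc1cc(C[C@@H](CO)[C@H](CO)Cc2cc(OC)c(O)c(OC)c2)cc(OC)c1O | target

Total step count: 4
Longest linear sequence: 4 steps (1 → 3 → 4 → 7 → 8)

**Steps most likely to fail**

1. Step 3 (new method). The chiral ligand may discriminate poorly between the two enantiotopic faces of an alkene whose substituents are both arylmethyl groups, and a slower chiral catalyst gives β-hydride elimination more time. The fallback uses known chemistry and sets out from 4. The established achiral system, Pd(OCOCF3)2 with N,N'-bis(2,6-dimethylphenyl)butane-2,3-diimine, p-TsOH and benzoquinone under CO (4 bar) in MeOH/THF at 20 °C, should add the two ester groups syn and give the racemic threo diester. This is 7 together with an equal amount of its mirror image, dimethyl (2S,3S)-2,3-bis[3,5-dimethoxy-4-(pivaloyloxy)benzyl]succinate F1. Preparative chromatography on a chiral stationary phase separates the two, and the route is rejoined at 7.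

2. Step 2. The double bond may migrate into conjugation before or after metathesis, giving truncated and propenyl by-products, and removal of the Z isomer may be incomplete; any Z alkene would end as the meso diester in step 3. The fallback sets out from pivaloyl chloride 2 and commercial 4-hydroxy-3,5-dimethoxybenzaldehyde and builds the alkene with fixed geometry. Acylation (Et3N, DMAP, CH2Cl2) gives 4-formyl-2,6-dimethoxyphenyl pivalate F2. Reduction with NaBH4 in MeOH/THF at 0 °C gives 4-(hydroxymethyl)-2,6-dimethoxyphenyl pivalate F3. PBr3 in CH2Cl2 at 0 °C gives 4-(bromomethyl)-2,6-dimethoxyphenyl pivalate F4. A twofold Stille coupling of F4 with commercial (E)-1,2-bis(tributylstannyl)ethene (Pd(PPh3)4, toluene, 80 °C) proceeds with retention of the alkene geometry and rejoins the route at 4 as the E isomer only.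

3. Step 4. The polyanionic phenoxide/alkoxide product may be retained on aluminium salts or oxidised in air during the basic work-up, and cleavage of the hindered pivalates may be incomplete. The fallback sets out from 7 and separates reduction from deacylation. LiBH4 in THF with a little MeOH reduces the methyl esters to give (2R,3R)-2,3-bis[3,5-dimethoxy-4-(pivaloyloxy)benzyl]butane-1,4-diol F5, whose stereocentres are no longer α to a carbonyl group. NaOMe in degassed MeOH then removes both pivalates by transesterification, and neutralisation with an acidic resin rejoins the route at 8. Any pivalate already lost in the borohydride stage is of no consequence.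

**Further compounds**
F1 | step 3 | dimethyl (2S,3S)-2,3-bis[3,5-dimethoxy-4-(pivaloyloxy)benzyl]succinate | COC(=O)[C@@H](Cc1cc(OC)c(OC(=O)C(C)(C)C)c(OC)c1)[C@H](Cc1cc(OC)c(OC(=O)C(C)(C)C)c(OC)c1)C(=O)OC
F2 | step 2 | 4-formyl-2,6-dimethoxyphenyl pivalate | O=Cc1cc(OC)c(OC(=O)C(C)(C)C)c(OC)c1
F3 | step 2 | 4-(hydroxymethyl)-2,6-dimethoxyphenyl pivalate | OCc1cc(OC)c(OC(=O)C(C)(C)C)c(OC)c1
F4 | step 2 | 4-(bromomethyl)-2,6-dimethoxyphenyl pivalate | BrCc1cc(OC)c(OC(=O)C(C)(C)C)c(OC)c1
F5 | step 4 | (2R,3R)-2,3-bis[3,5-dimethoxy-4-(pivaloyloxy)benzyl]butane-1,4-diol | COc1cc(C[C@@H](CO)[C@H](CO)Cc2cc(OC)c(OC(=O)C(C)(C)C)c(OC)c2)cc(OC)c1OC(=O)C(C)(C)C
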